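The numbers in the tables come from a simulation from invented constants, and the scatter is random.

At early times little starting material has gone, so the two runs ought to show directly how the rate follows the catalyst.

| flask | starting material | catalyst | time |
|---|---|---|---|
| winter | 0.800 M | 0.00400 M |  |
| midnight | 0.800 M | 0.00600 M |  |
| autumn | 0.800 M | 0.00980 M | 6.1 min |

| winter run: time / min | winter run: [product] / M | midnight run: time / min | midnight run: [product] / M |
|---|---|---|---|
| 0.24 | 0.019 | 0.24 | 0.018 |
| 0.46 | 0.036 | 0.46 | 0.051 |
| 0.88 | 0.065 | 0.88 | 0.088 |
| 1.7 | 0.109 | 1.7 | 0.164 |
| 3.2 | 0.196 | 3.2 | 0.290 |
| 6.1 | 0.355 | 6.1 | 0.483 |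

(each reading ± 0.004 M)

* reaction order in [catalyst] at the outset, round the charge of the winter run, defined at two percent of the starting material turned into product
* product in the autumn run at 6.1 min, as a share of the starting material charged

- Overall: starting material -> product, with catalyst as catalyst.
- Constant volume, constant temperature.
- The analysis sees a species whether free or bound.
- An order is taken over about fifteen percent of the charge, up and down.

We go to logarithms. At 0.88 min the winter run holds 0.065 M of product and the midnight run 0.088 M, so the log of that ratio over the log of the catalyst ratio gives an order of 0.747. But the scatter of 0.004 M puts an uncertainty of 0.189 on that figure, so we turn to the later readings, where the product is larger.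

Call D = C·t the dose, with C the catalyst charged and t the time. Let S₀ be the starting material charged and P the product. Then the winter run at 6.1 min gives 24.0 M⁻¹ min⁻¹ for κ = ln(S₀/(S₀−P))/D, the e-foldings of starting material per unit of dose. Read at one moment, κC is what is called a pseudo-first-order rate constant, and 1/(κC) plays the part of a time constant for the starting material.

At the same time the midnight run gives κ = 25.3 M⁻¹ min⁻¹. Does that difference mean an order above one? Not necessarily: the winter reading of κ at 3.2 min is lower still, 22.0 M⁻¹ min⁻¹, so κ climbs with dose within the winter run too. The midnight reading at 3.2 min has a dose between those of the two winter readings, and its κ = 23.4 M⁻¹ min⁻¹ falls between theirs. These readings of the two runs lie along one curve in dose, so we take the order as near one.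

The autumn run has a dose 1.63 times that of the midnight run at 6.1 min. Holding κ at the midnight value gives 78.0% of the charge as product in the autumn run. Yet κ climbed from the winter to the midnight reading at 6.1 min, and carrying that rise forward in a straight line with dose gives 27.7 M⁻¹ min⁻¹, hence 80.9%, our own estimate.

The forecast gives an order of 0.97 (0.8 to 1.1) and 80% (74% to 85%), a little below our figure, noting that "the two runs fall on nearly one curve".

The autumn run gives 80.6%, and the order comes to 1.0.

    catalyst + starting material → product + catalyst (40.32 M⁻¹ min⁻¹)
    catalyst + starting material ⇌ idle catalyst-substrate complex, settled at all times (0.3740 M⁻¹)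
    2 starting material ⇌ idle substrate dimer, settled at all times (0.5590 M⁻¹)

Where two percent of the starting material of the winter run have turned, the rate in the midnight run is 1.5 times that of the winter run, for a catalyst ratio of 1.50. Read as κ, the autumn result is 27.4 M⁻¹ min⁻¹, higher than the winter reading of 24.0 M⁻¹ min⁻¹ at 6.1 min. The product of the midnight run comes to half of the starting material charged at 4.76 min, which gives κ = 24.3 M⁻¹ min⁻¹.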